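## The problem

The target, 5,8-dihydroxy-7-methoxy-6-prenyl-3-(2,4,5-trimethoxyphenyl)chromen-4-one, is an isoflavone: benzene ring A is fused through C4a–C8a to the 4-pyranone ring C, and ring B hangs on C3 by a single aryl–vinyl bond. It has no stereocentre, so the difficulty is purely regiochemical, and it sits in ring A. Ring A is hexasubstituted: O1 on C8a, hydroxyl on C8, methoxy on C7, prenyl on C6, hydroxyl on C5 and the C4 carbonyl on C4a. With no ring hydrogen left, stepwise aromatic substitution would have to tell four oxygens apart (one in ring C, one methylated, two free) and put the prenyl group on the correct side of the methoxy group, the familiar 6- versus 8-prenyl ambiguity. The sensitive groups limit late chemistry: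
- the C5/C8 para-hydroquinone is oxidised to the quinone by air or oxidants;
- the prenyl group cyclises onto the neighbouring C5 hydroxyl in strong acid, is attacked by hydride-abstracting oxidants and excludes hydrogenolysis;
- ring B is a very electron-rich arene with two free positions;
- the C7 methyl ether must survive whatever frees the two phenols.

Stereocentres met on the way (a carbinol carbon, C3 of a chromanone) are erased again, so none needs control and none can exert control. The enabling feature is the sequence C5(O)–C6(C)–C7(OMe)–C8(O), which is the substitution pattern of a 3-methoxy-4-alkylcyclobutenedione; the remaining pair C8a(O1)=C4a is the double bond of a cyclic enol ether.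

## Retrosynthesis

**Freeing the phenols (20 from 19).** The last operation only removes two methoxymethyl groups from O5 and O8 of isoflavone 19. Acetal protection is chosen over silyl ethers because it must survive alkoxide base at 80 °C and a lithium amide. It is chosen over benzyl or isopropyl ethers because its removal needs neither hydrogen nor a boron halide next to the prenyl group. The forward step must stay below the acidity at which the prenyl group closes onto O5.

**The C2=C3 double bond (19 from 17).** Removing the unsaturation leads to isoflavanone 17. Its C3 hydrogen is benzylic and alpha to the ketone, so the enolate forms on one side only. The forward step must dehydrogenate through that enolate without a quinone oxidant, which the prenyl group would not tolerate.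

**The C3–C1' bond (17 from 15 and 16).** Cutting the bond to ring B gives chromanone 15 and commercial 1-bromo-2,4,5-trimethoxybenzene 16. This cut is preferred to building ring C around ring B, because it lets ring C be present, unsubstituted and robust, when ring A is made. C3 is the only enolisable carbon of 15, so the arylation has no regiochemical choice.

**Carbonyl and phenol masking (15 from 13).** Chromanone 15 comes from hydroquinone ketal 13 by acetalisation of both phenols and hydrolysis of the dioxolane. The phenols are capped while C4 is still a ketal, because neither is then hydrogen-bonded to a carbonyl and both react alike.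

**Ring A, bond C4a–C5 (13 from 10).** This is the disconnection that carries the plan. Opening ring A between C4a and C5 and folding C5–C8 back into a four-membered ring gives cyclobutenone 10. In 10 the carbonyl carbon is the future C5, and the prenyl-bearing, methoxy-bearing and carbinol carbons are the future C6, C7 and C8. The enol ether carbons of the attached dihydropyran are C8a and C4a. Compared with cuts inside ring C, this one removes the whole hexasubstituted benzene and replaces a regiochemical problem by connectivity. The forward reaction only has to be heated: four-electron ring opening, six-electron closure through ketene 11 and dienone 12, then tautomerisation.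

**Bond C8–C8a (10 from 5 and 8).** The carbinol carbon of 10 is joined to the enol ether carbon by adding vinyllithium 9, made from enol ether ketal 8, to cyclobutenedione 5. The two carbonyls of 5 differ: one is a vinylogous ester, the other a ketone. Attack at the ketone, next to the methoxy-bearing carbon, is what later places the methoxy group at C7 beside C8. Both partners are small and achiral.

**The enol ether ketal (8 from 7 and 6).** Direct ketalisation of 2,3-dihydro-4H-pyran-4-one is not relied on, since a vinylogous ester under acid takes up the diol at the enol ether carbon. Instead 8 is traced to bromo ketal 7 by loss of HBr, and 7 to tetrahydro-4H-pyran-4-one 6 by bromination in ethylene glycol. The symmetry of 6 and the quaternary ketal carbon of 7 leave each step one outcome.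

**The prenyl cyclobutenedione (5 from 4, 1 and 2).** Dione 5 is the rearrangement product of squarate adduct 4, which is dimethyl squarate 2 plus a prenyl nucleophile. A prenyl Grignard reagent would bond through its substituted terminus, so the nucleophile is prenylbarium chloride 3 from prenyl chloride 1, which reacts at the unsubstituted carbon.

## Roads not taken

**Alternative 1: ring C closed at C4–C4a by Friedel–Crafts acylation.** The cut is the bond from the carbonyl carbon to ring A.
- Forward step: (Z)-3-(2,5-diisopropoxy-3-methoxyphenoxy)-2-(2,4,5-trimethoxyphenyl)acrylic acid A1 is activated with trifluoroacetic anhydride, and its acylium ion attacks the only ortho carbon it can reach. This gives 5,8-diisopropoxy-7-methoxy-3-(2,4,5-trimethoxyphenyl)chromen-4-one A2.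
- Merits: it is convergent, ring B arrives with a cheap arylacetic acid, the closure has no regiochemical choice, and A2 is already at the chromone oxidation level. In this last respect it is better than the chosen plan, which spends steps 8 and 9 on a palladium arylation and a dehydrogenation.
- Weak points: A2 has a hydrogen at C6. The prenyl group must then be added to a ring deactivated by the carbonyl, in competition with the more nucleophilic ring B. A Claisen rearrangement from O5 would deliver the 1,1-dimethylallyl isomer. The aryloxy half of A1 needs a phenol with three differently substituted oxygens, which is the regiochemical problem moved elsewhere. Removing isopropyl ethers with a boron halide next to a prenyl group invites cyclisation.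
- Comparison: against the shorter ring C chemistry, the chosen plan sets a ring A in which the prenyl group and every oxygen are fixed by construction, before ring B is present.

**Alternative 2: ring A by Danheiser benzannulation.** The cut removes C5–C6, C7–C8 and C4a–C5.
- Forward step: 2,3-diisopropoxycyclobut-2-en-1-one A3 and the ynol ether 1-methoxy-5-methylhex-4-en-1-yne A4 are heated. Vinylketene formation, [2+2] addition, ring opening and six-electron closure give 4,5-diisopropoxy-3-methoxy-2-prenylphenol A5.
- Merits: this is the closest relative of the chosen plan. It also starts from squaric ester and carries the prenyl group in from the beginning. It is better in that A5 is reached in one intermolecular step, with no basic organolithium added to a dione with acidic allylic hydrogens.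
- Weak points: A5 has no ring C. The arylacetyl unit would have to be introduced at the single free position, which is flanked on both sides, under Lewis acid conditions in which an ortho-prenylphenol cyclises. The isopropyl ether on the future C8a must then be freed selectively from its neighbour on C8. Ring closure must choose that oxygen over the free C5 hydroxyl on the other side of the ketone, and the wrong choice gives the isomeric isoflavone. A4 is also a sensitive reagent to prepare.
- Comparison: the chosen plan makes ring A already fused to ring C, so O1 is never in question.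

**Alternative 3: carbene-catalysed crossed benzoin closure of C3–C4.** The cut is the bond between the carbonyl carbon and C3.
- Forward step: a triazolium-derived carbene turns the aldehyde of 3,6-diisopropoxy-4-methoxy-2-[2-oxo-2-(2,4,5-trimethoxyphenyl)ethoxy]benzaldehyde A6 into an acyl anion equivalent. This adds to the tethered ketone and gives racemic 3-hydroxy-5,8-diisopropoxy-7-methoxy-3-(2,4,5-trimethoxyphenyl)chroman-4-one A7. Dehydration then gives the isoflavone.
- Merits: the closure is catalytic, mild and well precedented for chromanones. Reaching the chromone by loss of water is gentler than the arylation and dehydrogenation pair of the chosen plan. In ring C chemistry this route is the better one.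
- Weak points: the aldehyde of A6 is flanked by two ortho oxygens and is electron-rich, and the ketone is a poor electrophile, so the addition may be slow and reversible. The stereocentre made is discarded. A7 again has a hydrogen at C6, and A6 needs a fully differentiated tetraoxygenated benzaldehyde made by linear aromatic chemistry.
- Comparison: the chosen plan sets against the gentler ring closure a single thermal step that delivers all six substituents of ring A in the right places.

Key step: step 6

Remark: the target has no stereocentre; compounds 4, 7, 10, 12 and 17 each carry one stereocentre that is formed racemic and later removed, so no configuration has to be set.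

## Route

Step 1
Reactants: 1 1-chloro-3-methylbut-2-ene (prenyl chloride); 2 dimethyl squarate (3,4-dimethoxycyclobut-3-ene-1,2-dione)
Product: 4 racemic 4-hydroxy-2,3-dimethoxy-4-(3-methylbut-2-en-1-yl)cyclobut-2-en-1-one, via prenylbarium chloride 3 (not isolated)
Conditions: BaI2, lithium biphenylide (2 equiv), THF, rt; then 1, –78 °C; then 2, –78 °C; H2O quench
Reagents that add atoms: none
Why: Allylbarium addition to a ketone carbonyl: the prenylbarium chloride formed at –78 °C bonds through its unsubstituted alpha carbon and adds in a 1,2 sense to one of the two equivalent carbonyls of 2, so the linear prenyl group is installed and not the 1,1-dimethylallyl isomer a Grignard reagent would give; the carbinol centre is racemic and is erased in step 2.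

Step 2
Reactants: 4 racemic 4-hydroxy-2,3-dimethoxy-4-(3-methylbut-2-en-1-yl)cyclobut-2-en-1-one
Product: 5 3-methoxy-4-(3-methylbut-2-en-1-yl)cyclobut-3-ene-1,2-dione
Conditions: (CF3CO)2O, THF, –78 °C to 0 °C; then H2O
Reagents that add atoms: water, O
Why: Standard conversion of a squarate 1,2-adduct into a 3-alkoxy-4-alkylcyclobutenedione: the trifluoroacetylated tertiary hydroxyl ionises with help from the methoxy groups, water adds to the methoxy-stabilised cation and methanol is lost, at temperatures where the prenyl alkene is not protonated.

Step 3
Reactants: 6 tetrahydro-4H-pyran-4-one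
Product: 7 racemic 6-bromo-1,4,8-trioxaspiro[4.5]decane
Conditions: Br2 (1 equiv), ethylene glycol, rt
Reagents that add atoms: bromine, BrBr; ethylene glycol, OCCO
Why: Direct alpha-bromoketalisation of a ketone in ethylene glycol: the HBr released catalyses ketal formation and the ketal is brominated through its enol ether; the symmetry of 6 allows only one monobromide, whose stereocentre is removed in step 4.

Step 4
Reactants: 7 racemic 6-bromo-1,4,8-trioxaspiro[4.5]decane
Product: 8 1,4,8-trioxaspiro[4.5]dec-6-ene
Conditions: KOtBu, DMSO, rt; distilled and stored over K2CO3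
Reagents that add atoms: none
Why: E2 dehydrobromination of an alpha-bromo ketal, the classical route to enone ketals: the ketal carbon is quaternary, so the only beta hydrogens are on C7 next to the ring oxygen and the alkene can form only as the C6=C7 enol ether; the product is kept basic because the allylic ketal ionises easily.

Step 5
Reactants: 8 1,4,8-trioxaspiro[4.5]dec-6-ene; 5 3-methoxy-4-(3-methylbut-2-en-1-yl)cyclobut-3-ene-1,2-dione
Product: 10 racemic 4-hydroxy-3-methoxy-2-(3-methylbut-2-en-1-yl)-4-(1,4,8-trioxaspiro[4.5]dec-6-en-7-yl)cyclobut-2-en-1-one, via vinyllithium 9 (not isolated)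
Conditions: t-BuLi, THF, –78 °C to 0 °C; then 5, THF, –78 °C; H2O quench; filtration through Et3N-deactivated silica
Reagents that add atoms: none
Why: Alpha-lithiation of a cyclic enol ether (as with dihydropyran and silylated glycals) followed by 1,2-addition to a cyclobutenedione: C1 of 5 is a vinylogous ester carbonyl and is deactivated, so the vinyllithium attacks C2 beside the methoxy-bearing carbon, which later places the methoxy group at C7; the carbinol centre is racemic and is destroyed in step 6.

Step 6
Reactants: 10 racemic 4-hydroxy-3-methoxy-2-(3-methylbut-2-en-1-yl)-4-(1,4,8-trioxaspiro[4.5]dec-6-en-7-yl)cyclobut-2-en-1-one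
Product: 13 7-methoxy-6-(3-methylbut-2-en-1-yl)spiro[chromane-4,2'-[1,3]dioxolane]-5,8-diol, via dienylketene 11 (not isolated), via cyclohexadienone 12 (not isolated)
Conditions: toluene (degassed), 110 °C, argon
Reagents that add atoms: none
Why: This is the Moore rearrangement, the thermal ring expansion of a 4-alkenyl-4-hydroxycyclobutenone to a hydroquinone. Heating opens the C1–C4 bond of the cyclobutenone in a conrotatory four-electron process to dienylketene 11. The selectivity the step needs is torquoselectivity: the donor hydroxyl on C4 turns outward, which turns the dihydropyranyl group inward, cis to the ketene. A thermally allowed disrotatory six-electron electrocyclisation then joins the electrophilic ketene carbon (C5) to the nucleophilic beta carbon of the enol ether (C4a), closing ring A as a six-membered carbocycle in cyclohexadienone 12 with matched polarity. Loss of the C4a hydrogen to oxygen aromatises 12 to hydroquinone 13, which makes the sequence irreversible. No stereocentre remains: the carbinol centre of 10 and the sp3 C4a of 12 are both erased. Regiochemistry is not decided here but by the connectivity of 10, whose carbonyl, prenyl-bearing, methoxy-bearing and carbinol carbons become C5, C6, C7 and C8, and whose enol ether carbons become C4a and C8a. The conditions are neutral and reagent-free, as the ketal and prenyl group require, and oxygen is excluded because 13 is an electron-rich hydroquinone.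

Step 7
Reactants: 13 7-methoxy-6-(3-methylbut-2-en-1-yl)spiro[chromane-4,2'-[1,3]dioxolane]-5,8-diol
Product: 15 7-methoxy-5,8-bis(methoxymethoxy)-6-(3-methylbut-2-en-1-yl)chroman-4-one, via bis(methoxymethyl) ether 14 (not isolated)
Conditions: MOMCl, iPr2NEt, CH2Cl2, 0 °C to 40 °C; aqueous NaHCO3 wash, concentrate; then PPTS, acetone–H2O, rt to 40 °C
Reagents that add atoms: chloromethyl methyl ether, COCCl; water, O
Why: Phenol O-alkylation, then ketal hydrolysis: both phenols are capped while C4 is still a ketal, so neither is tied up in a hydrogen bond to a carbonyl; the dioxolane on the very electron-rich benzylic carbon should then hydrolyse under pyridinium catalysis, leaving the aryl methoxymethyl ethers.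

Step 8
Reactants: 15 7-methoxy-5,8-bis(methoxymethoxy)-6-(3-methylbut-2-en-1-yl)chroman-4-one; 16 1-bromo-2,4,5-trimethoxybenzene
Product: 17 racemic 7-methoxy-5,8-bis(methoxymethoxy)-6-(3-methylbut-2-en-1-yl)-3-(2,4,5-trimethoxyphenyl)chroman-4-one
Conditions: Pd(OAc)2 (cat.), XPhos, NaOtBu, toluene, 80 °C
Reagents that add atoms: none
Why: Palladium-catalysed alpha-arylation of a ketone enolate (Buchwald–Hartwig type), a known route from chroman-4-ones to isoflavanones: C3 is the only enolisable carbon, the bulky electron-rich phosphine copes with the ortho-substituted electron-rich bromide, and the hindered, more acidic product enolate resists a second arylation; the C3 stereocentre is racemic and is removed in step 9.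

Step 9
Reactants: 17 racemic 7-methoxy-5,8-bis(methoxymethoxy)-6-(3-methylbut-2-en-1-yl)-3-(2,4,5-trimethoxyphenyl)chroman-4-one
Product: 19 7-methoxy-5,8-bis(methoxymethoxy)-6-(3-methylbut-2-en-1-yl)-3-(2,4,5-trimethoxyphenyl)-4H-chromen-4-one, via lithium enolate 18 (not isolated)
Conditions: LiN(SiMe3)2, THF, –78 °C; then PhS(Cl)=NtBu, –78 °C to rt
Reagents that add atoms: none
Why: Mukaiyama dehydrogenation: the enolate is sulfenylated at C3 by N-tert-butylbenzenesulfinimidoyl chloride and the adduct undergoes syn elimination with a C2 hydrogen, giving the C2=C3 double bond at low temperature without a quinone or hypervalent iodine oxidant that could attack the prenyl group or the electron-rich rings.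

Step 10
Reactants: 19 7-methoxy-5,8-bis(methoxymethoxy)-6-(3-methylbut-2-en-1-yl)-3-(2,4,5-trimethoxyphenyl)-4H-chromen-4-one
Product: 20 5,8-dihydroxy-7-methoxy-6-(3-methylbut-2-en-1-yl)-3-(2,4,5-trimethoxyphenyl)-4H-chromen-4-one (CNP0109753.0)
Conditions: HCl (1 M in MeOH), THF, 0 °C to 40 °C, argon
Reagents that add atoms: none
Why: Acid-catalysed acetal exchange of aryl methoxymethyl ethers with methanol, routine for prenylated flavonoids: the O5 ether beside the carbonyl should cleave first, the excess methanol traps the methoxymethyl cation as dimethoxymethane before it can alkylate ring B, and the freed C5 hydroxyl is hydrogen-bonded to the carbonyl, which lowers its tendency to add to the prenyl group.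

## Compound list

1 | 1-chloro-3-methylbut-2-ene (prenyl chloride) | CC(C)=CCCl | starting material
2 | dimethyl squarate | COC1=C(OC)C(=O)C1=O | starting material
3 | prenylbarium chloride | CC(C)=CC[Ba]Cl | intermediate (not isolated)
4 | racemic 4-hydroxy-2,3-dimethoxy-4-(3-methylbut-2-en-1-yl)cyclobut-2-en-1-one | COC1=C(OC)C(O)(CC=C(C)C)C1=O | intermediate
5 | 3-methoxy-4-(3-methylbut-2-en-1-yl)cyclobut-3-ene-1,2-dione | COC1=C(CC=C(C)C)C(=O)C1=O | intermediate
6 | tetrahydro-4H-pyran-4-one | O=C1CCOCC1 | starting material
7 | racemic 6-bromo-1,4,8-trioxaspiro[4.5]decane | BrC1COCCC12OCCO2 | intermediate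
8 | 1,4,8-trioxaspiro[4.5]dec-6-ene | C1=CC2(CCO1)OCCO2 | intermediate
9 | 7-lithio-1,4,8-trioxaspiro[4.5]dec-6-ene | [Li]C1=CC2(CCO1)OCCO2 | intermediate (not isolated)
10 | racemic 4-hydroxy-3-methoxy-2-(3-methylbut-2-en-1-yl)-4-(1,4,8-trioxaspiro[4.5]dec-6-en-7-yl)cyclobut-2-en-1-one | COC1=C(CC=C(C)C)C(=O)C1(O)C1=CC2(CCO1)OCCO2 | intermediate
11 | (Z)-4-hydroxy-3-methoxy-2-(3-methylbut-2-en-1-yl)-4-(1,4,8-trioxaspiro[4.5]dec-6-en-7-yl)buta-1,3-dien-1-one, hydroxyl trans to the ketene-bearing carbon | O=C=C(CC=C(C)C)/C(OC)=C(/O)C1=CC2(CCO1)OCCO2 | intermediate (not isolated)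
12 | racemic 8-hydroxy-7-methoxy-6-(3-methylbut-2-en-1-yl)-2,3-dihydrospiro[chromene-4,2'-[1,3]dioxolan]-5(4aH)-one | O=C1C(CC=C(C)C)=C(OC)C(O)=C2OCCC3(OCCO3)C12 | intermediate (not isolated)
13 | 7-methoxy-6-(3-methylbut-2-en-1-yl)spiro[chromane-4,2'-[1,3]dioxolane]-5,8-diol | Oc1c(CC=C(C)C)c(OC)c(O)c2OCCC3(OCCO3)c12 | intermediate
14 | 7-methoxy-5,8-bis(methoxymethoxy)-6-(3-methylbut-2-en-1-yl)spiro[chromane-4,2'-[1,3]dioxolane] | COCOc1c(CC=C(C)C)c(OC)c(OCOC)c2OCCC3(OCCO3)c12 | intermediate (not isolated)
15 | 7-methoxy-5,8-bis(methoxymethoxy)-6-(3-methylbut-2-en-1-yl)chroman-4-one | COCOc1c(CC=C(C)C)c(OC)c(OCOC)c2OCCC(=O)c12 | intermediate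
16 | 1-bromo-2,4,5-trimethoxybenzene | COc1cc(OC)c(Br)cc1OC | starting material
17 | racemic 7-methoxy-5,8-bis(methoxymethoxy)-6-(3-methylbut-2-en-1-yl)-3-(2,4,5-trimethoxyphenyl)chroman-4-one | COCOc1c(CC=C(C)C)c(OC)c(OCOC)c2OCC(c3cc(OC)c(OC)cc3OC)C(=O)c12 | intermediate
18 | lithium enolate of 17 (lithium 7-methoxy-5,8-bis(methoxymethoxy)-6-(3-methylbut-2-en-1-yl)-3-(2,4,5-trimethoxyphenyl)-2H-chromen-4-olate) | COCOc1c(CC=C(C)C)c(OC)c(OCOC)c2OCC(c3cc(OC)c(OC)cc3OC)=C(O[Li])c12 | intermediate (not isolated)
19 | 7-methoxy-5,8-bis(methoxymethoxy)-6-(3-methylbut-2-en-1-yl)-3-(2,4,5-trimethoxyphenyl)-4H-chromen-4-one | COCOc1c(CC=C(C)C)c(OC)c(OCOC)c2occ(-c3cc(OC)c(OC)cc3OC)c(=O)c12 | intermediate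
20 | 5,8-dihydroxy-7-methoxy-6-(3-methylbut-2-en-1-yl)-3-(2,4,5-trimethoxyphenyl)-4H-chromen-4-one | COc1cc(OC)c(-c2coc3c(O)c(OC)c(CC=C(C)C)c(O)c3c2=O)cc1OC | target

## Step count and least certain steps

Total steps: 10. Longest linear sequence: 8 steps (steps 3 to 10 from 6; the squarate branch, steps 1, 2 and 5 to 10, is equally long).

**Step 6 (key step).** The allylic ketal and tertiary carbinol of 10 may ionise before the ring opens, with loss of the ketal or of water. The electron-rich hydroquinone may also be oxidised by air during isolation. The fallback removes the ionisable ketal and keeps the ring expansion. It sets out from 5 and returns at 15. Commercial 2,3-dihydro-4H-pyran-4-one would be reduced (NaBH4, CeCl3·7H2O, MeOH) to racemic 3,4-dihydro-2H-pyran-4-ol F1 and silylated (iPr3SiCl, imidazole) to racemic 4-(triisopropylsilyloxy)-3,4-dihydro-2H-pyran F2. Lithiation with t-BuLi, as for a silylated glycal, would give the 6-lithio derivative F3, and addition to 5 the cyclobutenone adduct F4. Thermolysis in toluene would give racemic 7-methoxy-6-prenyl-4-(triisopropylsilyloxy)chromane-5,8-diol F5, and MOMCl with iPr2NEt its bis(methoxymethyl) ether F6. Bu4NF would free racemic 7-methoxy-5,8-bis(methoxymethoxy)-6-prenylchroman-4-ol F7, and Dess–Martin periodinane would oxidise this benzylic alcohol to 15.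

**Step 5.** The basic vinyllithium may take a proton from the doubly activated allylic CH2 of 5 instead of adding, and leftover t-BuLi may attack 5. The fallback sets out from 8 and returns at 10. The lithiated enol ether would be quenched with Bu3SnCl to give 7-(tributylstannyl)-1,4,8-trioxaspiro[4.5]dec-6-ene F8, which can be purified. Tin–lithium exchange with n-BuLi would regenerate 9 free of other bases. Transmetalation with CeCl3 would give the far less basic organocerium reagent (1,4,8-trioxaspiro[4.5]dec-6-en-7-yl)cerium dichloride F9, which would add to 5 to give 10.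

**Step 1.** The allylbarium may lose its alpha selectivity if it equilibrates, or excess reductant may transfer an electron to the squarate. The fallback sets out from 2 and returns at 5. Allylmagnesium bromide (THF, –78 °C), which has no regiochemical choice, would give racemic 4-allyl-4-hydroxy-2,3-dimethoxycyclobut-2-en-1-one F10. (CF3CO)2O then water would give 3-allyl-4-methoxycyclobut-3-ene-1,2-dione F11. Cross-metathesis with 2-methylbut-2-ene, using the phosphine-free second-generation Hoveyda–Grubbs catalyst RuCl2(H2IMes)(=CH-C6H4-2-OiPr) in CH2Cl2 at 40 °C, would convert the allyl group into the prenyl group of 5.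

**Step 8.** Oxidative addition and reductive elimination may be slow with the ortho-substituted, electron-rich bromide. Meanwhile the chromanone enolate may open by retro-oxa-Michael elimination of the phenoxide. The fallback sets out from 15, returns at 19 and also bypasses step 9. Dehydrogenation of 15 as in step 9 (LiN(SiMe3)2, then PhS(Cl)=NtBu) at its unhindered secondary enolate would give 7-methoxy-5,8-bis(methoxymethoxy)-6-prenyl-4H-chromen-4-one F12. Iodine and pyridine in CHCl3 would give the 3-iodochromone F13. Suzuki coupling with commercial (2,4,5-trimethoxyphenyl)boronic acid (Pd(PPh3)4, Na2CO3, dimethoxyethane–H2O, 80 °C) would give 19.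

**Step 9.** Carbon–sulfur bond formation at the hindered, aryl-stabilised tertiary enolate may be slow, returning 17 or giving reaction at oxygen. The fallback sets out from 17 and returns at 19. The potassium enolate (KN(SiMe3)2, THF, –78 °C) would be hydroxylated with 2-(phenylsulfonyl)-3-phenyloxaziridine to racemic 3-hydroxy-7-methoxy-5,8-bis(methoxymethoxy)-6-prenyl-3-(2,4,5-trimethoxyphenyl)chroman-4-one F14. Dehydration of this tertiary alcohol across C2–C3 with Burgess reagent (benzene, 50 °C) would give 19.

**Step 10.** The slower cleavage of the O8 ether may require acidity at which the prenyl group cyclises onto the already freed C5 hydroxyl to a dimethylchroman. The fallback changes the protecting group to one removed by fluoride. It sets out from 13 and returns at 20.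
- 2-(Trimethylsilyl)ethoxymethyl chloride with iPr2NEt would give the bis-ether ketal F15, and PPTS in wet acetone the chromanone F16.
- Arylation with 16 as in step 8 would give racemic isoflavanone F17, and dehydrogenation as in step 9 the isoflavone F18.
- Bu4NF in THF and N,N'-dimethylpropyleneurea at 60 °C under argon, followed by mild acidification, would free both phenols to give 20.

## Further compounds

F1 | step 6 | racemic 3,4-dihydro-2H-pyran-4-ol | OC1CCOC=C1
F2 | step 6 | racemic 4-(triisopropylsilyloxy)-3,4-dihydro-2H-pyran | CC(C)[Si](OC1CCOC=C1)(C(C)C)C(C)C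
F3 | step 6 | racemic 6-lithio-4-(triisopropylsilyloxy)-3,4-dihydro-2H-pyran | [Li]C1=CC(O[Si](C(C)C)(C(C)C)C(C)C)CCO1
F4 | step 6 | 4-hydroxy-3-methoxy-2-(3-methylbut-2-en-1-yl)-4-[4-(triisopropylsilyloxy)-3,4-dihydro-2H-pyran-6-yl]cyclobut-2-en-1-one (mixture of two racemic diastereomers) | COC1=C(CC=C(C)C)C(=O)C1(O)C1=CC(O[Si](C(C)C)(C(C)C)C(C)C)CCO1
F5 | step 6 | racemic 7-methoxy-6-(3-methylbut-2-en-1-yl)-4-(triisopropylsilyloxy)chromane-5,8-diol | CC(C)[Si](OC1CCOc2c(O)c(OC)c(CC=C(C)C)c(O)c12)(C(C)C)C(C)C
F6 | step 6 | racemic 7-methoxy-5,8-bis(methoxymethoxy)-6-(3-methylbut-2-en-1-yl)-4-(triisopropylsilyloxy)chromane | COCOc1c(CC=C(C)C)c(OC)c(OCOC)c2OCCC(O[Si](C(C)C)(C(C)C)C(C)C)c12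
F7 | step 6 | racemic 7-methoxy-5,8-bis(methoxymethoxy)-6-(3-methylbut-2-en-1-yl)chroman-4-ol | COCOc1c(CC=C(C)C)c(OC)c(OCOC)c2OCCC(O)c12
F8 | step 5 | 7-(tributylstannyl)-1,4,8-trioxaspiro[4.5]dec-6-ene | CCCC[Sn](CCCC)(CCCC)C1=CC2(CCO1)OCCO2
F9 | step 5 | (1,4,8-trioxaspiro[4.5]dec-6-en-7-yl)cerium dichloride | Cl[Ce](Cl)C1=CC2(CCO1)OCCO2
F10 | step 1 | racemic 4-allyl-4-hydroxy-2,3-dimethoxycyclobut-2-en-1-one | COC1=C(OC)C(O)(CC=C)C1=O
F11 | step 1 | 3-allyl-4-methoxycyclobut-3-ene-1,2-dione | COC1=C(CC=C)C(=O)C1=O
F12 | step 8 | 7-methoxy-5,8-bis(methoxymethoxy)-6-(3-methylbut-2-en-1-yl)-4H-chromen-4-one | COCOc1c(CC=C(C)C)c(OC)c(OCOC)c2occc(=O)c12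
F13 | step 8 | 3-iodo-7-methoxy-5,8-bis(methoxymethoxy)-6-(3-methylbut-2-en-1-yl)-4H-chromen-4-one | COCOc1c(CC=C(C)C)c(OC)c(OCOC)c2occ(I)c(=O)c12
F14 | step 9 | racemic 3-hydroxy-7-methoxy-5,8-bis(methoxymethoxy)-6-(3-methylbut-2-en-1-yl)-3-(2,4,5-trimethoxyphenyl)chroman-4-one | COCOc1c(CC=C(C)C)c(OC)c(OCOC)c2OCC(O)(c3cc(OC)c(OC)cc3OC)C(=O)c12
F15 | step 10 | 7-methoxy-6-(3-methylbut-2-en-1-yl)-5,8-bis{[2-(trimethylsilyl)ethoxy]methoxy}spiro[chromane-4,2'-[1,3]dioxolane] | C[Si](C)(C)CCOCOc1c(CC=C(C)C)c(OC)c(OCOCC[Si](C)(C)C)c2OCCC3(OCCO3)c12
F16 | step 10 | 7-methoxy-6-(3-methylbut-2-en-1-yl)-5,8-bis{[2-(trimethylsilyl)ethoxy]methoxy}chroman-4-one | C[Si](C)(C)CCOCOc1c(CC=C(C)C)c(OC)c(OCOCC[Si](C)(C)C)c2OCCC(=O)c12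
F17 | step 10 | racemic 7-methoxy-6-(3-methylbut-2-en-1-yl)-3-(2,4,5-trimethoxyphenyl)-5,8-bis{[2-(trimethylsilyl)ethoxy]methoxy}chroman-4-one | C[Si](C)(C)CCOCOc1c(CC=C(C)C)c(OC)c(OCOCC[Si](C)(C)C)c2OCC(c3cc(OC)c(OC)cc3OC)C(=O)c12
F18 | step 10 | 7-methoxy-6-(3-methylbut-2-en-1-yl)-3-(2,4,5-trimethoxyphenyl)-5,8-bis{[2-(trimethylsilyl)ethoxy]methoxy}-4H-chromen-4-one | C[Si](C)(C)CCOCOc1c(CC=C(C)C)c(OC)c(OCOCC[Si](C)(C)C)c2occ(-c3cc(OC)c(OC)cc3OC)c(=O)c12
A1 | alternative 1 | (Z)-3-(2,5-diisopropoxy-3-methoxyphenoxy)-2-(2,4,5-trimethoxyphenyl)acrylic acid | OC(=O)/C(c1cc(OC)c(OC)cc1OC)=C\Oc1cc(OC(C)C)cc(OC)c1OC(C)C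
A2 | alternative 1 | 5,8-diisopropoxy-7-methoxy-3-(2,4,5-trimethoxyphenyl)-4H-chromen-4-one | COc1cc(OC)c(-c2coc3c(OC(C)C)c(OC)cc(OC(C)C)c3c2=O)cc1OC
A3 | alternative 2 | 2,3-diisopropoxycyclobut-2-en-1-one | CC(C)OC1=C(OC(C)C)C(=O)C1
A4 | alternative 2 | 1-methoxy-5-methylhex-4-en-1-yne | COC#CCC=C(C)C
A5 | alternative 2 | 4,5-diisopropoxy-3-methoxy-2-(3-methylbut-2-en-1-yl)phenol | CC(C)Oc1cc(O)c(CC=C(C)C)c(OC)c1OC(C)C
A6 | alternative 3 | 3,6-diisopropoxy-4-methoxy-2-[2-oxo-2-(2,4,5-trimethoxyphenyl)ethoxy]benzaldehyde | COc1cc(OC)c(C(=O)COc2c(OC(C)C)c(OC)cc(OC(C)C)c2C=O)cc1OC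
A7 | alternative 3 | racemic 3-hydroxy-5,8-diisopropoxy-7-methoxy-3-(2,4,5-trimethoxyphenyl)chroman-4-one | COc1cc(OC)c(C2(O)COc3c(OC(C)C)c(OC)cc(OC(C)C)c3C2=O)cc1OC
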